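**Retrosynthetic overview**

1. Target 19 ⇐ bis-silyl ether 18 (fluoride) ⇐ aryl bromide 17 (Stille prenylation at C5′); the acid-sensitive prenyl group enters only after the acylation.
2. 17 ⇐ acid 15 by the C4–C4a disconnection: an intramolecular Friedel–Crafts acylation closes ring C (the pyran-4-one), the only ring formed in the route, with O1–C2=C3 already in place.
3. 15 ⇐ tert-butyl ester 14 ⇐ enol tosylate 13 + phenol 3. The O1–C2 bond is made by vinylic substitution under basic conditions, so the resorcinol-type ring reacts through oxygen and not through carbon (no Pechmann-type coumarin formation).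
4. 13 ⇐ tert-butyl arylacetate 11 ⇐ aldehyde 7 (one-carbon homologation) ⇐ 5-bromovanillin 4. Compound 4 carries its methyl on O3′, so the methyl is moved to O4′ by demethylation and selective re-methylation; 3 ⇐ 5-methoxyresorcinol 1.
5. Feature on which the strategy rests: C4a of ring A is ortho to O1, ortho to C5–OMe and para to C7–O. It is therefore a strongly activated carbon of the 1,3,5-trioxygenated ring A, and the C4–C4a bond can be made last by acylation.

Key step: step 11

Remark: the target has no stereocentre and is achiral, so no enantiocontrol is needed; the only stereo-elements are C=C geometries of intermediates.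
Assumption: enol ether 8 is used as its E/Z mixture (E drawn). Compounds 12–16 are drawn Z, the geometry able to close; any E isomer is carried along, because it should equilibrate with Z under the conditions of step 11.

Step 1
Reactants: 1 5-methoxyresorcinol; 2 triisopropylsilyl chloride
Product: 3 3-methoxy-5-(triisopropylsilyloxy)phenol
Conditions: TIPSCl (1.0 equiv), imidazole, DMF, 0 °C → rt
Reagents that add atoms: triisopropylsilyl chloride (2), CC(C)[Si](Cl)(C(C)C)C(C)C
Why: Imidazole-mediated silylation of a phenol; with one equivalent of silyl chloride the symmetrical diol should give mainly the mono-ether, and diol and bis-ether are separable and recyclable.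

Step 2
Reactants: 4 5-bromovanillin
Product: 5 3-bromo-4,5-dihydroxybenzaldehyde
Conditions: AlCl3, pyridine, CH2Cl2, reflux; aq. HCl work-up
Reagents that add atoms: none
Why: Lewis-acid-assisted demethylation of an ortho-hydroxy aryl methyl ether; aluminium chelates the two adjacent oxygens and pyridine takes up the methyl group, while aldehyde and bromide are inert.

Step 3
Reactants: 5 3-bromo-4,5-dihydroxybenzaldehyde
Product: 6 3-bromo-5-hydroxy-4-methoxybenzaldehyde
Conditions: MeI (1.1 equiv), Li2CO3, DMF, 40 °C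
Reagents that add atoms: iodomethane, CI
Why: Selective Williamson O-methylation of the more acidic phenol; O4 is para to the formyl group and ortho to bromine, so the weak base ionises only this hydroxyl.

Step 4
Reactants: 6 3-bromo-5-hydroxy-4-methoxybenzaldehyde; 2 triisopropylsilyl chloride
Product: 7 3-bromo-4-methoxy-5-(triisopropylsilyloxy)benzaldehyde
Conditions: TIPSCl, imidazole, DMF, rt
Reagents that add atoms: triisopropylsilyl chloride (2), CC(C)[Si](Cl)(C(C)C)C(C)C
Why: Standard phenol silylation; the triisopropylsilyl ether tolerates the ylide, acid, enolate and Pd chemistry that follow and is removed by fluoride at the end.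

Step 5
Reactants: 7 3-bromo-4-methoxy-5-(triisopropylsilyloxy)benzaldehyde
Product: 8 1-bromo-2-methoxy-5-(2-methoxyethenyl)-3-(triisopropylsilyloxy)benzene (E/Z mixture)
Conditions: MeOCH2PPh3Cl, KHMDS, THF, 0 °C → rt
Reagents that add atoms: (methoxymethyl)triphenylphosphonium chloride, COC[P+](c1ccccc1)(c1ccccc1)c1ccccc1.[Cl-]
Why: Wittig methoxymethylenation of an unhindered aromatic aldehyde; the double-bond geometry is irrelevant because both isomers hydrolyse to the same aldehyde.

Step 6
Reactants: 8 1-bromo-2-methoxy-5-(2-methoxyethenyl)-3-(triisopropylsilyloxy)benzene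
Product: 10 2-[3-bromo-4-methoxy-5-(triisopropylsilyloxy)phenyl]acetic acid, via arylacetaldehyde 9 (not isolated)
Conditions: 2 M aq. HCl, THF, 45 °C; then pH 4 (NaH2PO4), NaClO2, 2-methyl-2-butene, t-BuOH, 0 °C → rt
Reagents that add atoms: water, O; sodium chlorite, [Na+].[O-]Cl=O
Why: Acid hydrolysis of the enol ether followed directly by Pinnick oxidation, so the self-condensing arylacetaldehyde is never stored; the alkene scavenger keeps hypochlorite off the arene and the aryl silyl ether tolerates dilute acid.

Step 7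
Reactants: 10 2-[3-bromo-4-methoxy-5-(triisopropylsilyloxy)phenyl]acetic acid
Product: 11 tert-butyl 2-[3-bromo-4-methoxy-5-(triisopropylsilyloxy)phenyl]acetate
Conditions: tert-butyl 2,2,2-trichloroacetimidate, CH2Cl2/cyclohexane, rt
Reagents that add atoms: tert-butyl 2,2,2-trichloroacetimidate, CC(C)(C)OC(=N)C(Cl)(Cl)Cl
Why: tert-Butyl esterification with a trichloroacetimidate, activated by the carboxylic acid itself; no base or strong acid is present, so the silyl ether is untouched.

Step 8
Reactants: 11 tert-butyl 2-[3-bromo-4-methoxy-5-(triisopropylsilyloxy)phenyl]acetate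
Product: 13 tert-butyl (Z)-2-[3-bromo-4-methoxy-5-(triisopropylsilyloxy)phenyl]-3-(tosyloxy)prop-2-enoate, via lithium enolate 12 (not isolated)
Conditions: LiHMDS, HCO2Et, THF, −78 → 0 °C; then TsCl, N-methylimidazole, 0 °C → rt
Reagents that add atoms: ethyl formate, CCOC=O; p-toluenesulfonyl chloride, Cc1ccc(cc1)S(Cl)(=O)=O
Why: Crossed Claisen formylation of the arylacetate gives the lithium-chelated formyl-ester enolate (oxygen cis to the ester), and O-sulfonylation by the N-sulfonylimidazolium formed in situ should fix this as the Z enol tosylate and avoid C-chlorination.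

Step 9
Reactants: 13 tert-butyl (Z)-2-[3-bromo-4-methoxy-5-(triisopropylsilyloxy)phenyl]-3-(tosyloxy)prop-2-enoate; 3 3-methoxy-5-(triisopropylsilyloxy)phenol
Product: 14 tert-butyl (Z)-2-[3-bromo-4-methoxy-5-(triisopropylsilyloxy)phenyl]-3-[3-methoxy-5-(triisopropylsilyloxy)phenoxy]prop-2-enoate
Conditions: 3 (1.05 equiv), K2CO3, DABCO (20 mol%), MeCN, rt
Reagents that add atoms: none
Why: Nucleophilic vinylic substitution (addition–elimination) of the vinylogous acyl tosylate by the phenoxide, with DABCO directing attack to C3; a good nucleofuge should give mainly retention (Z), and anhydrous carbonate in acetonitrile should leave the hindered silyl ethers in place.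

Step 10
Reactants: 14 tert-butyl (Z)-2-[3-bromo-4-methoxy-5-(triisopropylsilyloxy)phenyl]-3-[3-methoxy-5-(triisopropylsilyloxy)phenoxy]prop-2-enoate
Product: 15 (Z)-2-[3-bromo-4-methoxy-5-(triisopropylsilyloxy)phenyl]-3-[3-methoxy-5-(triisopropylsilyloxy)phenoxy]prop-2-enoic acid
Conditions: TFA/CH2Cl2 (1:4), 1,3-dimethoxybenzene (cation trap), 0 °C → rt
Reagents that add atoms: none
Why: Acidolysis of the tert-butyl ester with loss of isobutene; aryl triisopropylsilyl ethers and the push–pull aryloxyacrylate tolerate anhydrous TFA, and the trap keeps stray tert-butyl cation off the electron-rich aryloxy ring.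

Step 11
Reactants: 15 (Z)-2-[3-bromo-4-methoxy-5-(triisopropylsilyloxy)phenyl]-3-[3-methoxy-5-(triisopropylsilyloxy)phenoxy]prop-2-enoic acid
Product: 17 3-[3-bromo-4-methoxy-5-(triisopropylsilyloxy)phenyl]-5-methoxy-7-(triisopropylsilyloxy)chromen-4-one, via mixed anhydride 16 (not isolated)
Conditions: TFAA (3 equiv), CH2Cl2, 0 °C → rt
Reagents that add atoms: none
Why: TFAA converts acid 15 into the mixed anhydride 16, which ionises to an acyl cation stabilised by the enol-ether oxygen (resonance form O=C=C(Ar)–CH=O+Ar′); the cation attacks the aryloxy ring at a carbon ortho to the ether oxygen, and proton loss gives the chromone. The closest known reaction type is the cyclodehydration of 3-aryloxyacrylic and aryloxyfumaric acids to chromones, an intramolecular Friedel–Crafts acylation. Ring C closes in a six-membered mode, exo with respect to the acylium C≡O and endo with respect to the arene C4a=C8a bond; no stereocentre is formed. Alkene geometry should not be limiting, because in the cation (and in the C2-protonated enol ether) the C2–C3 bond has single-bond character, so an E isomer can rotate into the reactive Z form. The step needs site selectivity between the two carbons ortho to the ether oxygen, which are electronically similar; attack at the one next to methoxy (giving 5-OMe/7-OSi) is expected because the triisopropylsilyl group crowds its own neighbour, much as an N-triisopropylsilyl group shields the α-positions of pyrrole, and this steric prediction must be checked on the first run by NOE/HMBC assignment. The bromide and both aryl silyl ethers are inert to TFAA/TFA, which is why bromine stands in for the prenyl group at this stage.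

Step 12
Reactants: 17 3-[3-bromo-4-methoxy-5-(triisopropylsilyloxy)phenyl]-5-methoxy-7-(triisopropylsilyloxy)chromen-4-one
Product: 18 5-methoxy-3-[4-methoxy-3-(3-methylbut-2-enyl)-5-(triisopropylsilyloxy)phenyl]-7-(triisopropylsilyloxy)chromen-4-one
Conditions: tributyl(3-methylbut-2-enyl)stannane, Pd(PPh3)4 (10 mol%), toluene, 105 °C
Reagents that add atoms: tributyl(3-methylbut-2-enyl)stannane, CCCC[Sn](CCCC)(CCCC)CC=C(C)C
Why: Stille cross-coupling of the aryl bromide with a prenylstannane, where reductive elimination from the less hindered allyl terminus should deliver the linear prenyl group; the neutral fluoride-free medium spares chromone and silyl ethers, and loss of a silyl group here would be harmless.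

Step 13
Reactants: 18 5-methoxy-3-[4-methoxy-3-(3-methylbut-2-enyl)-5-(triisopropylsilyloxy)phenyl]-7-(triisopropylsilyloxy)chromen-4-one
Product: 19 7-hydroxy-3-[3-hydroxy-4-methoxy-5-(3-methylbut-2-enyl)phenyl]-5-methoxychromen-4-one
Conditions: TBAF (2.5 equiv), AcOH (2.5 equiv), THF, 0 °C
Reagents that add atoms: none
Why: Fluoride cleavage of both aryl silyl ethers; the acetic acid buffer protects the chromone C2 from base-induced ring opening, and the prenyl group, which is ortho to OMe and not to a free phenol, is unaffected.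

**Compound list**

1 | 5-methoxyresorcinol | COc1cc(O)cc(O)c1 | starting material
2 | triisopropylsilyl chloride | CC(C)[Si](Cl)(C(C)C)C(C)C | starting material
3 | 3-methoxy-5-(triisopropylsilyloxy)phenol | COc1cc(O)cc(O[Si](C(C)C)(C(C)C)C(C)C)c1 | intermediate
4 | 5-bromovanillin | COc1cc(C=O)cc(Br)c1O | starting material
5 | 3-bromo-4,5-dihydroxybenzaldehyde | O=Cc1cc(O)c(O)c(Br)c1 | intermediate
6 | 3-bromo-5-hydroxy-4-methoxybenzaldehyde | COc1c(O)cc(C=O)cc1Br | intermediate
7 | 3-bromo-4-methoxy-5-(triisopropylsilyloxy)benzaldehyde | COc1c(O[Si](C(C)C)(C(C)C)C(C)C)cc(C=O)cc1Br | intermediate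
8 | 1-bromo-2-methoxy-5-(2-methoxyethenyl)-3-(triisopropylsilyloxy)benzene (E/Z mixture, E drawn) | COc1c(O[Si](C(C)C)(C(C)C)C(C)C)cc(/C=C/OC)cc1Br | intermediate
9 | 2-[3-bromo-4-methoxy-5-(triisopropylsilyloxy)phenyl]acetaldehyde (not isolated) | COc1c(O[Si](C(C)C)(C(C)C)C(C)C)cc(CC=O)cc1Br | intermediate
10 | 2-[3-bromo-4-methoxy-5-(triisopropylsilyloxy)phenyl]acetic acid | COc1c(O[Si](C(C)C)(C(C)C)C(C)C)cc(CC(=O)O)cc1Br | intermediate
11 | tert-butyl 2-[3-bromo-4-methoxy-5-(triisopropylsilyloxy)phenyl]acetate | COc1c(O[Si](C(C)C)(C(C)C)C(C)C)cc(CC(=O)OC(C)(C)C)cc1Br | intermediate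
12 | lithium (Z)-2-[3-bromo-4-methoxy-5-(triisopropylsilyloxy)phenyl]-3-tert-butoxy-3-oxoprop-1-en-1-olate (not isolated) | [Li+].[O-]/C=C(\C(=O)OC(C)(C)C)c1cc(Br)c(OC)c(O[Si](C(C)C)(C(C)C)C(C)C)c1 | intermediate
13 | tert-butyl (Z)-2-[3-bromo-4-methoxy-5-(triisopropylsilyloxy)phenyl]-3-(tosyloxy)prop-2-enoate | Cc1ccc(cc1)S(=O)(=O)O/C=C(\C(=O)OC(C)(C)C)c1cc(Br)c(OC)c(O[Si](C(C)C)(C(C)C)C(C)C)c1 | intermediate
14 | tert-butyl (Z)-2-[3-bromo-4-methoxy-5-(triisopropylsilyloxy)phenyl]-3-[3-methoxy-5-(triisopropylsilyloxy)phenoxy]prop-2-enoate | CC(C)(C)OC(=O)/C(=C\Oc1cc(OC)cc(O[Si](C(C)C)(C(C)C)C(C)C)c1)c1cc(Br)c(OC)c(O[Si](C(C)C)(C(C)C)C(C)C)c1 | intermediate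
15 | (Z)-2-[3-bromo-4-methoxy-5-(triisopropylsilyloxy)phenyl]-3-[3-methoxy-5-(triisopropylsilyloxy)phenoxy]prop-2-enoic acid | OC(=O)/C(=C\Oc1cc(OC)cc(O[Si](C(C)C)(C(C)C)C(C)C)c1)c1cc(Br)c(OC)c(O[Si](C(C)C)(C(C)C)C(C)C)c1 | intermediate
16 | mixed anhydride of 15 with trifluoroacetic acid (not isolated) | O=C(OC(=O)C(F)(F)F)/C(=C\Oc1cc(OC)cc(O[Si](C(C)C)(C(C)C)C(C)C)c1)c1cc(Br)c(OC)c(O[Si](C(C)C)(C(C)C)C(C)C)c1 | intermediate
17 | 3-[3-bromo-4-methoxy-5-(triisopropylsilyloxy)phenyl]-5-methoxy-7-(triisopropylsilyloxy)chromen-4-one | COc1c(O[Si](C(C)C)(C(C)C)C(C)C)cc(-c2coc3cc(O[Si](C(C)C)(C(C)C)C(C)C)cc(OC)c3c2=O)cc1Br | intermediate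
18 | 5-methoxy-3-[4-methoxy-3-(3-methylbut-2-enyl)-5-(triisopropylsilyloxy)phenyl]-7-(triisopropylsilyloxy)chromen-4-one | COc1c(O[Si](C(C)C)(C(C)C)C(C)C)cc(-c2coc3cc(O[Si](C(C)C)(C(C)C)C(C)C)cc(OC)c3c2=O)cc1CC=C(C)C | intermediate
19 | 7-hydroxy-3-[3-hydroxy-4-methoxy-5-(3-methylbut-2-enyl)phenyl]-5-methoxychromen-4-one | COc1c(O)cc(-c2coc3cc(O)cc(OC)c3c2=O)cc1CC=C(C)C | target

**Step count**

Total steps: 13. Longest linear sequence: 12 steps (steps 2–13, from 5-bromovanillin 4 to 19).

**Steps most likely to fail**

1. Step 11. The closure may leak to the ring carbon next to the silyloxy group, since the two ortho carbons differ mainly in crowding. Slow E→Z equilibration may allow intermolecular acylation. Acid may also cut the aryl vinyl ether before acylation, with recombination through carbon.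
 Fallback: a route in which the C4–C4a bond exists from the start, setting out from aldehyde 6 and returning at 17. Aldehyde 6 is protected with MOMCl/iPr2NEt as 3-bromo-4-methoxy-5-(methoxymethoxy)benzaldehyde F1. Commercial 1-(2,4-dihydroxy-6-methoxyphenyl)ethanone is converted with NaH/MOMCl into 1-[2-methoxy-4,6-bis(methoxymethoxy)phenyl]ethanone F2. Claisen–Schmidt condensation of the two (KOH, EtOH) gives (E)-3-[3-bromo-4-methoxy-5-(methoxymethoxy)phenyl]-1-[2-methoxy-4,6-bis(methoxymethoxy)phenyl]prop-2-en-1-one F3. Oxidative 1,2-aryl migration with Tl(NO3)3 in MeOH/HC(OMe)3 gives racemic 2-[3-bromo-4-methoxy-5-(methoxymethoxy)phenyl]-3,3-dimethoxy-1-[2-methoxy-4,6-bis(methoxymethoxy)phenyl]propan-1-one F4. HCl in MeOH at reflux removes the acetal protecting groups and closes the pyranone to 3-(3-bromo-5-hydroxy-4-methoxyphenyl)-7-hydroxy-5-methoxychromen-4-one F5. Silylation of both phenols (TIPSCl, imidazole, DMF) gives 17.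

2. Step 9. The phenoxide may attack sulfur (sulfonyl transfer) instead of C3. The hindered α-aryl acrylate may add slowly. A silyl group may migrate between phenoxide and aryl silyl ether under the basic conditions.
 Fallback: a halide nucleofuge with no second electrophilic centre, setting out from 11 and returning at 14. Ester 11 is formylated (LiHMDS, HCO2Et) and the product is isolated after acidic work-up as tert-butyl (Z)-2-[3-bromo-4-methoxy-5-(triisopropylsilyloxy)phenyl]-3-hydroxyprop-2-enoate F6. Vilsmeier chlorination ((COCl)2, cat. DMF, CH2Cl2, 0 °C) gives tert-butyl (Z)-3-chloro-2-[3-bromo-4-methoxy-5-(triisopropylsilyloxy)phenyl]prop-2-enoate F7 (either geometry serves). Addition–elimination with phenol 3 (K2CO3, MeCN) gives 14.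

3. Step 12. The prenyl group may transfer through its γ-terminus (1,1-dimethylallyl isomer). Oxidative addition into the electron-rich ortho-methoxy C–Br bond may be slow, and protodebromination may compete.
 Fallback: allylation followed by olefin cross-metathesis, setting out from 17 and returning at 18. Stille coupling of 17 with allyltributylstannane (Pd(PPh3)4, toluene, 100 °C), which has no regiochemical ambiguity, gives 3-[3-allyl-4-methoxy-5-(triisopropylsilyloxy)phenyl]-5-methoxy-7-(triisopropylsilyloxy)chromen-4-one F8. Cross-metathesis with excess 2-methyl-2-butene (Grubbs second-generation catalyst, CH2Cl2, 40 °C) gives 18.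

**Further compounds**

F1 | step 11 | 3-bromo-4-methoxy-5-(methoxymethoxy)benzaldehyde | COCOc1cc(C=O)cc(Br)c1OC
F2 | step 11 | 1-[2-methoxy-4,6-bis(methoxymethoxy)phenyl]ethanone | CC(=O)c1c(OC)cc(OCOC)cc1OCOC
F3 | step 11 | (E)-3-[3-bromo-4-methoxy-5-(methoxymethoxy)phenyl]-1-[2-methoxy-4,6-bis(methoxymethoxy)phenyl]prop-2-en-1-one | COCOc1cc(/C=C/C(=O)c2c(OC)cc(OCOC)cc2OCOC)cc(Br)c1OC
F4 | step 11 | 2-[3-bromo-4-methoxy-5-(methoxymethoxy)phenyl]-3,3-dimethoxy-1-[2-methoxy-4,6-bis(methoxymethoxy)phenyl]propan-1-one (racemic) | COC(OC)C(C(=O)c1c(OC)cc(OCOC)cc1OCOC)c1cc(Br)c(OC)c(OCOC)c1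
F5 | step 11 | 3-(3-bromo-5-hydroxy-4-methoxyphenyl)-7-hydroxy-5-methoxychromen-4-one | COc1c(O)cc(-c2coc3cc(O)cc(OC)c3c2=O)cc1Br
F6 | step 9 | tert-butyl (Z)-2-[3-bromo-4-methoxy-5-(triisopropylsilyloxy)phenyl]-3-hydroxyprop-2-enoate | O/C=C(\C(=O)OC(C)(C)C)c1cc(Br)c(OC)c(O[Si](C(C)C)(C(C)C)C(C)C)c1
F7 | step 9 | tert-butyl (Z)-3-chloro-2-[3-bromo-4-methoxy-5-(triisopropylsilyloxy)phenyl]prop-2-enoate | Cl/C=C(\C(=O)OC(C)(C)C)c1cc(Br)c(OC)c(O[Si](C(C)C)(C(C)C)C(C)C)c1
F8 | step 12 | 3-[3-allyl-4-methoxy-5-(triisopropylsilyloxy)phenyl]-5-methoxy-7-(triisopropylsilyloxy)chromen-4-one | COc1c(O[Si](C(C)C)(C(C)C)C(C)C)cc(-c2coc3cc(O[Si](C(C)C)(C(C)C)C(C)C)cc(OC)c3c2=O)cc1CC=C
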